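# Synthesis proposal for CNP0246965.1 (a spiro-iridal)

## The problem

Numbering used throughout (iridal numbering): C1 = CHO; C2 (bears CH3-25) = C7; chain C3(H2OH)–C4–C5 on C6; ring B = C6–C7–C8–C9–C10–C11 (C10 bears CH3-30 and OH); C11 is the spiro atom; cyclopentane = C11–C12–C13–C14–C26 (C26 bears OH); C14 bears C15; C15 bears C27H2OH and is doubly bonded to C16; then C17=C18, C19(=C28H2), C20, C21, C22=C23(CH3)2. The target is (2Z,6R,10S,11S,14S,15E,17E,26S).

- The core is a spiro[4.5]decane whose quaternary C11 is flanked by three stereocentres (C6, C10, C26), with C14 one atom further. On ring B, C26, the C6 chain and the C10 hydroxyl are mutually cis; on the cyclopentane, the C26 hydroxyl is trans to the C14 substituent and syn to C10.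
- Ring B carries a tetrasubstituted exocyclic enal (C7=C2) with the formyl group cis to the more hindered C6. Sterically controlled olefinations place the carbonyl group on the other side, and the geometry can be lost through the dienol.
- The C14 substituent is a cross-conjugated trienyl carbinol (15E, 17E) with a prenyl terminus. It is sensitive to acid, peracid and Pd–H, and it is itself a diene, so it must come late.
- Two primary, one secondary and one tertiary hydroxyl and one aldehyde must end up at the right oxidation levels.
- The feature that makes the key step possible: C26–OH and C3–OH are the two ends of the carbon path C26–C11–C6–C5–C4–C3. Joining C3 to C26 (retro-reduction, retro-Baeyer–Villiger) closes a cyclohexanone ring A′ (C3, C4, C5, C6, C11, C26). Ring A′ shares C6–C11 with ring B and C11–C26 with the cyclopentane.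
- With C7 as a carbonyl, ring A′ is the [4+2] adduct of a 2-oxydiene C26=C3(O)–C4=C5 and the ring-B alkene C11=C6. The cyclopentane atoms C12–C13–C14 are the three-atom tether of an intramolecular Diels–Alder reaction.
- Only C14 then has to be set beforehand, and C14 is the central carbon of a 3-substituted glutarate.

## Retrosynthesis

**42 ⇒ 41 ⇒ 40.** No skeletal bond is cut. The two silyl ethers of 41 are removed last. The C1 aldehyde and the C27 carbinol are both traced to carboxyl derivatives in 40 (an N-methoxy-N-methylamide and a tert-butyl ester), so that one hydride step gives both without an alcohol/aldehyde differentiation problem.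

**40 ⇒ 30 + 36 (cut C15=C16).** An aldol condensation joins the ester arm on C14 to the trienal 36. A cut at C16–C17 by cross-coupling would need a stereodefined 2-metallated allylic alcohol on the hindered core. The C15=C16 cut instead uses the acetate arm that the glutarate provides and gives the E-enoate by elimination. 36 is three steps from 31 and 32 (via 34 and 35). The forward reaction must tolerate one free tertiary alcohol and must not deprotonate the unsaturated amide.

**30 ⇒ 29 ⇒ 27 ⇒ 24 + 25 (cut C2–C1, then C7–C2).** The Z-enal is traced to the exocyclic enol triflate 29, which comes from the regiospecific enolate of the acetyl enone 27, which comes from the C7 enol triflate 24 and stannane 25. An olefination of a C7 ketone would put the carbonyl group trans to C6. Here the enone conformation (methyl away from C6) writes the geometry into the enolate, and carbonylation transfers it to carbon.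

**24 ⇒ 23 ⇒ 22 ⇒ 21 (cut C10–CH3).** The tertiary carbinol is made by methyl addition to the C10 ketone. The nucleophile must add to the face opposite C26–O and C5, which sit on the same face of ring B. The ketone is released from a dimethyl ketal while C7 is masked as the triflate.

**21 ⇒ 20 ⇒ 18 ⇒ 17 (reconnect C3 to C26).** Lactone reduction and Baeyer–Villiger oxidation in reverse turn the hydroxypropyl chain and the C26 carbinol into one cyclohexanone. The precursor 17 has two heteroatom stereo-relationships fewer, and C26–O is set by retention in the migration. The forward sequence needs the C7 enone to stay inert to peracid, which a conjugated ketone does.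

**17 ⇒ 15 ⇒ 14 (cut C26–C11 and C5–C6; key step).** The intramolecular Diels–Alder reaction of siloxydiene 15 closes ring A′ and the cyclopentane and sets C11, C6 and C26 from C14. The precursor 14 is a monocyclic, non-enolisable quinone monoketal with one stereocentre. This cut is preferred to cuts at C14–C26 or C11–C12 because it is the only one that makes the quaternary centre and its cis neighbour C6 in the same event.

**14 ⇒ 13 ⇒ 12 ⇒ 11 ⇒ 10 ⇒ 9 ⇒ 8 ⇒ 3 ⇒ 1 + 2 + 4.** Oxidative dearomatisation gives the dienophile from phenol 13. The vinyl ketone and the ester arm are the two differentiated carboxyls of hemiester 10, made by catalytic desymmetrisation of the meso anhydride 9. The diacid 8 comes from aldehyde 3 and malonate 4, and 3 from bromophenol 1 and allyl alcohol 2.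

## Roads not taken

**Alternative 1:** (the most obvious) Cut C14–C26, as the presumed biosynthesis does. The forward key step is a Lewis-acid carbonyl-ene (Prins) cyclisation of the monocyclic C26 aldehyde A1 onto C14=C15, with hydrogen transfer from C16 giving the triene. A1 already contains the quaternary C11 with C6 and C10 in place, the masked Z-enal and the whole acid-sensitive polyene, so the key step leaves the hardest part unsolved. The step must also control C26 and C14 relative to C11, the cis/trans sense of a five-ring ene closure, and H-transfer from C16 rather than C27, all in the presence of a Lewis acid and a triene. The chosen plan makes C11, C6 and C26 in one step from a flat precursor and brings the polyene in afterwards.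

**Alternative 2:** Cut C11–C12 by a semipinacol ring expansion. The allylic cyclobutanol A2 would be epoxidised to A3, which would rearrange to the spiro ketol A4, setting C10 and C11 together stereospecifically (migration anti to the epoxide C–O bond). The required epoxide A3 must form on the same face as the pseudo-axial C6 allyl group, against the steric bias, and nothing in A2 can direct it there. A4 then still needs α-functionalisation at C14, a trans-selective reduction at C26, and conversion of an isopropenyl group into the Z-enal. C6 is not relayed, and the step count after the key step is higher than in the chosen plan.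

**Alternative 3:** Cut C14–C15. The spiro-fused cyclopentene oxide A5 would be opened trans at C14 by an alkenyl metal derived from vinyl iodide A6, attaching the complete side chain and setting C14 and C26 at once. This is convergent, but A5 already holds C6, C10, C11 and the Z-enal, which would have to be built one by one on a cyclohexanone. The epoxide face and the opening regiochemistry are further control problems, and the organometallic step must spare a masked enal. The chosen plan uses one stereocentre (C14) to set three others and keeps the side-chain union as a simple aldol condensation.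

Key step: step 9

**Remarks.**
- Assumption on step 4: (DHQD)2AQN is taken to give the (S)-hemiester 10, as for 3-alkylglutaric anhydrides; if the sense is opposite, its pseudo-enantiomer (DHQ)2AQN is used.
- Compounds 1, 2, 4, 25, 31 and 32 (32 as its aqueous solution) are taken as commercial.

## Route

Step 1
Reactants: 1 3-bromo-4-methoxyphenol; 2 prop-2-en-1-ol
Product: 3 3-(5-hydroxy-2-methoxyphenyl)propanal
Conditions: Pd(OAc)2 (cat.), P(o-tol)3, Bu4NCl, NaHCO3, DMF, 90 °C
Reagents that add atoms: none
Why: Heck arylation of allyl alcohol; the aryl group adds to the terminal carbon and β-hydride elimination towards the carbinol gives the enol, hence the saturated aldehyde. The free phenol is tolerated.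

Step 2
Reactants: 3 3-(5-hydroxy-2-methoxyphenyl)propanal; 4 diethyl malonate
Product: 8 3-[2-(5-hydroxy-2-methoxyphenyl)ethyl]pentanedioic acid, via alkylidenemalonate 5 (not isolated), via tetraester 6 (not isolated), via tetraacid 7 (not isolated)
Conditions: 4 (2.2 equiv), piperidine, AcOH (cat.), PhMe, reflux (−H2O); NaOEt (cat.), EtOH, 50 °C; then 6 M HCl, reflux
Reagents that add atoms: water, O
Why: Knoevenagel condensation, Michael addition of a second malonate, then acid hydrolysis with double decarboxylation, the standard entry to 3-substituted glutaric acids. The future C14 is created as a prochiral carbon.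

Step 3
Reactants: 8 3-[2-(5-hydroxy-2-methoxyphenyl)ethyl]pentanedioic acid
Product: 9 3-[2-(2,6-dioxooxan-4-yl)ethyl]-4-methoxyphenyl acetate (meso anhydride)
Conditions: Ac2O, 110 °C
Reagents that add atoms: acetic anhydride, CC(=O)OC(C)=O
Why: Dehydration to the six-membered cyclic anhydride. The phenol is acetylated in the same operation and stays masked until step 6.

Step 4
Reactants: 9 meso anhydride
Product: 10 (3S)-3-[2-(5-acetoxy-2-methoxyphenyl)ethyl]-5-methoxy-5-oxopentanoic acid
Conditions: MeOH (10 equiv), (DHQD)2AQN (10 mol %), Et2O, −25 °C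
Reagents that add atoms: methanol, CO
Why: Catalytic enantioselective alcoholysis (desymmetrisation) of a meso 3-alkylglutaric anhydride by a bis-cinchona-alkaloid general base. The catalyst selects one enantiotopic carbonyl and so sets C14, the only stereocentre not made by substrate control.

Step 5
Reactants: 10 (3S)-hemiester
Product: 11 1-tert-butyl 5-methyl (3R)-3-[2-(5-acetoxy-2-methoxyphenyl)ethyl]pentanedioate
Conditions: t-BuOC(=NH)CCl3, BF3·OEt2 (cat.), CH2Cl2–cyclohexane, rt
Reagents that add atoms: tert-butyl 2,2,2-trichloroacetimidate, CC(C)(C)OC(=N)C(Cl)(Cl)Cl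
Why: Acid-catalysed tert-butylation of the acid through the imidate. The tert-butyl ester (the later C15–C27 arm) is inert to the magnesium amide, Grignard, borohydride and organocerium reagents used before it is needed; the descriptor changes by priority only.

Step 6
Reactants: 11 mixed diester
Product: 12 tert-butyl (3R)-3-[2-(5-hydroxy-2-methoxyphenyl)ethyl]-5-[methoxy(methyl)amino]-5-oxopentanoate
Conditions: MeNH(OMe)·HCl (3 equiv), i-PrMgCl (7 equiv), THF, −20 → 0 °C
Reagents that add atoms: N,O-dimethylhydroxylamine hydrochloride, CNOC.Cl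
Why: Aminolysis of the methyl ester by the chloromagnesium amide; the tert-butyl ester does not react. The aryl acetate is cleaved by the same reagent, which frees the phenol without a separate step.

Step 7
Reactants: 12 N-methoxy-N-methylamide
Product: 13 tert-butyl (3R)-3-[2-(5-hydroxy-2-methoxyphenyl)ethyl]-5-oxohept-6-enoate
Conditions: CH2=CHMgBr (3.5 equiv), THF, −78 → 0 °C; inverse quench into cold aq. NaHSO4
Reagents that add atoms: vinylmagnesium bromide, C=C[Mg]Br
Why: Grignard addition stops at the chelated tetrahedral intermediate and gives the vinyl ketone on work-up. The acidic inverse quench keeps the liberated amine protonated and prevents its conjugate addition.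

Step 8
Reactants: 13 phenolic vinyl ketone
Product: 14 tert-butyl (3R)-3-[2-(6,6-dimethoxy-3-oxocyclohexa-1,4-dien-1-yl)ethyl]-5-oxohept-6-enoate
Conditions: PhI(OAc)2, MeOH, 0 °C
Reagents that add atoms: methanol, CO
Why: Oxidative dearomatisation of a 4-methoxyphenol to the quinone monoketal. It gives a non-enolisable, achiral dienone that carries the tether on the β-carbon (C11) and keeps C10 as a masked ketone.

Step 9
Reactants: 14 quinone monoketal vinyl ketone
Product: 17 tricyclic diketone (ring A′ ketone at C3; ring B enone C7(=O)–C8=C9 with C10 dimethyl ketal; A′/B cis-fused at C6–C11, A′/cyclopentane trans-fused at C11–C26; CH2CO2t-Bu on C14 trans to C3; C6, C11, C14, C26 as in 42), via silyl dienol ether 15 (not isolated), via cycloadduct silyl enol ether 16 (not isolated)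
Conditions: TBSCl, KHMDS, THF, −78 °C (in-situ trapping); then PhMe, BHT (cat.), 100 °C; then TBAF, AcOH, THF, 0 °C
Reagents that add atoms: none
Why: In-situ O-silylation of the kinetic α′-enolate of the vinyl ketone gives the (Z)-2-siloxy-1,3-diene 15 (C26=C3(OSi)–C4=C5), whose nucleophilic terminus C26 is polarity-matched with the β-carbon C11 of the quinone monoketal; heating closes C26–C11 and C5–C6 in a normal-demand intramolecular Diels–Alder reaction of the nona-1,6,8-triene type (closest known types: siloxydiene/quinone-monoketal cycloadditions and the anionic intramolecular double Michael reaction). Ring A′ is closed as the cyclohexene of the [4+2] event and the cyclopentane by the three-atom tether C12–C13–C14 (formally 5-exo at C11). C11 and C6 come out cis (C26 and C5 on the same face of ring B) because the diene adds suprafacially to the ring alkene. C26 is set by the endo mode: with the C7 carbonyl under the diene the tether is exo at C11, which gives the trans-hydrindane in which C3 (the later C26–O) is syn to C10. The absolute sense comes from C14 alone: allylic 1,3-strain with the (Z)-siloxy group holds C14–H in the diene plane, so the dienophile, held by C13, adds to the face opposite the CH2CO2t-Bu arm, which places the arm trans to C3 and syn to C6 as in 42. The step needs endo over exo selectivity and a single diene face; the first is supported by secondary overlap with C7=O and the matched polarisation, the second by the tether stereocentre, and ring B has no stereocentre of its own that could mismatch. Buffered fluoride then cleaves the enol ether to the C3 ketone without epimerising C26 or C6.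

Step 10
Reactants: 17 tricyclic diketone
Product: 18 tricyclic ε-lactone (C26–O–C3(=O)–C4–C5–C6), otherwise as 17
Conditions: m-CPBA, NaHCO3, CH2Cl2, 0 °C → rt
Reagents that add atoms: 3-chloroperoxybenzoic acid, O=C(OO)c1cccc(Cl)c1
Why: Baeyer–Villiger oxidation of the saturated C3 ketone; the secondary C26 migrates in preference to C4H2 and with retention, which fixes C26–O syn to C10. The conjugated C7 ketone and its electron-poor alkene do not react.

Step 11
Reactants: 18 ε-lactone enone
Product: 20 C7 enol triflate (C7(OTf)=C8, C9H2), lactone and ketal retained, via lithium enolate 19 (not isolated)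
Conditions: L-Selectride (1.05 equiv), THF, −78 °C; then PhNTf2, −78 → 0 °C
Reagents that add atoms: N-phenylbis(trifluoromethanesulfonimide), O=S(=O)(N(c1ccccc1)S(=O)(=O)C(F)(F)F)C(F)(F)F
Why: Conjugate hydride addition to the β-unsubstituted cyclohexenone gives the C7/C8 enolate regiospecifically, and O-triflation traps it. C7 is thereby masked against the later methyl addition and prepared for C–C coupling; C6 is not enolised.

Step 12
Reactants: 20 enol triflate lactone
Product: 21 diol (C26–OH and C3H2–OH; spiro[4.5]decene with C7 triflate, C10 dimethyl ketal, CH2CO2t-Bu on C14)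
Conditions: LiBH4, THF, 0 °C → rt
Reagents that add atoms: none
Why: Borohydride reduction of the lactone releases the hydroxypropyl chain and the C26 carbinol together. The tert-butyl ester, the ketal and the enol triflate are inert to LiBH4.

Step 13
Reactants: 21 diol
Product: 22 bis-TBS ether (C3–OTBS, C26–OTBS)
Conditions: TBSCl (2.5 equiv), imidazole, DMAP (cat.), DMF, 40 °C
Reagents that add atoms: tert-butyldimethylsilyl chloride, CC(C)(C)[Si](C)(C)Cl
Why: Standard silylation of the primary and secondary alcohols. The bulky C26–OTBS, which lies over C10, later reinforces the facial bias at C10.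

Step 14
Reactants: 22 ketal
Product: 23 C10 ketone
Conditions: PPTS, acetone–H2O (10:1), 40 °C
Reagents that add atoms: water, O
Why: Mild hydrolysis of the dimethyl ketal. The enol triflate, silyl ethers and tert-butyl ester are stable to PPTS, and the enol triflate does not readily move into conjugation under these conditions.

Step 15
Reactants: 23 C10 ketone
Product: 24 C10 tertiary alcohol (CH3 trans, OH cis to C26 and to the C6 chain)
Conditions: MeLi, CeCl3, THF, −78 °C
Reagents that add atoms: methyllithium, [Li]C
Why: Organocerium 1,2-addition, a weakly basic nucleophile that does not enolise the β,γ-unsaturated ketone or touch the ester. C26–OTBS and the C5 chain occupy the same face of ring B, so methyl should add from the opposite (C12) face and give the 10S carbinol.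

Step 16
Reactants: 24 enol triflate; 25 tributyl(1-ethoxyethenyl)stannane
Product: 27 C7 acetyl enone (C8=C7–C2(=O)CH3), via 2-ethoxydiene 26 (not isolated)
Conditions: Pd(PPh3)4 (cat.), LiCl, THF, 65 °C; then aq. oxalic acid, THF, rt
Reagents that add atoms: water, O
Why: Stille coupling of the enol triflate with an α-alkoxyvinylstannane; the 2-alkoxydiene hydrolyses under very mild acid to the methyl ketone. This brings in C2 and C25.

Step 17
Reactants: 27 acetyl enone
Product: 29 (Z)-exocyclic enol triflate (C7=C2(CH3)OTf, OTf cis to C6), via lithium (Z)-enolate 28 (not isolated)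
Conditions: Li, NH3(l), THF, t-BuOH (1 equiv), −78 °C; evaporate NH3; then PhNTf2, THF, 0 °C
Reagents that add atoms: N-phenylbis(trifluoromethanesulfonimide), O=S(=O)(N(c1ccccc1)S(=O)(=O)C(F)(F)F)C(F)(F)F
Why: Dissolving-metal reduction gives the exocyclic enolate regiospecifically, with protonation at C8. The radical anion keeps the s-trans arrangement in which the methyl avoids C6, so the oxygen ends up cis to C6, and O-triflation preserves this geometry.

Step 18
Reactants: 29 (Z)-enol triflate
Product: 30 (Z)-N-methoxy-N-methyl amide (C7=C2(CH3)–C1(=O)N(OMe)Me, C1 cis to C6)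
Conditions: Pd(OAc)2 (cat.), Xantphos, CO (1 atm), MeNH(OMe)·HCl, Et3N, PhMe, 80 °C
Reagents that add atoms: carbon monoxide, [C-]#[O+]; N,O-dimethylhydroxylamine hydrochloride, CNOC.Cl
Why: Palladium-catalysed aminocarbonylation of an enol triflate proceeds with retention of alkene geometry. The amide is a latent aldehyde that survives enolate chemistry and is reduced only to the aldehyde level.

Step 19
Reactants: 31 6-methylhept-5-en-2-one; 32 2,2-dimethoxyacetaldehyde
Product: 34 (2E)-1,1-dimethoxy-8-methylnona-2,7-dien-4-one, via aldol 33 (not isolated)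
Conditions: NaOH (aq), MeOH, 0 °C → rt
Reagents that add atoms: none
Why: Claisen–Schmidt condensation of a methyl ketone with a non-enolisable aldehyde; condensation at the methyl group and E geometry are favoured under equilibrating conditions.

Step 20
Reactants: 34 enone acetal
Product: 35 (2E)-1,1-dimethoxy-8-methyl-4-methylidenenona-2,7-diene
Conditions: Ph3PCH3Br, KOt-Bu, THF, 0 °C → rt
Reagents that add atoms: methyltriphenylphosphonium bromide, C[P+](c1ccccc1)(c1ccccc1)c1ccccc1.[Br-]
Why: Wittig methylenation of the enone carbonyl (1,2-addition) gives the 2-substituted 1,3-diene; the acetal is inert.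

Step 21
Reactants: 35 diene acetal
Product: 36 (2E)-8-methyl-4-methylidenenona-2,7-dienal
Conditions: oxalic acid (cat.), THF–H2O, rt
Reagents that add atoms: water, O
Why: Mild hydrolysis of an allylic acetal; the E enal is retained. The aldehyde is used fresh because it can dimerise by cycloaddition.

Step 22
Reactants: 30 (Z)-amide tert-butyl ester; 36 trienal
Product: 40 tert-butyl (15E,17E)-trienoate (C15(CO2t-Bu)=C16H–C17H=C18H–C19(=CH2)–…), via dilithium salt 37 (not isolated), via aldol adduct 38 (not isolated), via mesylate 39 (not isolated)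
Conditions: LDA (2.2 equiv), THF, −78 °C; 36; aq. NH4Cl work-up; crude aldol: MsCl, Et3N, CH2Cl2, 0 °C; then DBU, rt
Reagents that add atoms: none
Why: Aldol addition of the ester enolate (the C10 alkoxide is carried as its lithium salt) to the non-enolisable trienal, then mesylation of the secondary aldol hydroxyl and E1cB elimination. The elimination should give the conjugated E-enoate (ester trans to C17) from either aldol diastereomer; the hindered tertiary C10–OH is not mesylated.

Step 23
Reactants: 40 trienoate amide
Product: 41 3,26-bis-O-TBS ether of 42 (C1 aldehyde, C27 carbinol)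
Conditions: DIBAL-H (6 equiv), CH2Cl2, −78 → −20 °C; aq. Rochelle salt
Reagents that add atoms: none
Why: DIBAL reduces the tert-butyl ester 1,2 to the allylic alcohol and the N-methoxy-N-methylamide to a chelated hemiaminal that gives the aldehyde only on work-up. Both termini reach their final oxidation levels in one step without isomerising C2=C7.

Step 24
Reactants: 41 bis-silyl ether
Product: 42 CNP0246965.1
Conditions: HF·pyridine, pyridine, THF, 0 °C → rt
Reagents that add atoms: none
Why: Buffered fluoride cleaves the primary and secondary TBS ethers. The conditions are only weakly acidic, so the trienyl carbinol and the Z-enal should survive.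

## Compound list

1 | 3-bromo-4-methoxyphenol | COc1ccc(O)cc1Br | starting material
2 | prop-2-en-1-ol | C=CCO | starting material
3 | 3-(5-hydroxy-2-methoxyphenyl)propanal | COc1ccc(O)cc1CCC=O | intermediate
4 | diethyl malonate | CCOC(=O)CC(=O)OCC | starting material
5 | diethyl 2-[3-(5-hydroxy-2-methoxyphenyl)propylidene]propanedioate | CCOC(=O)C(=CCCc1cc(O)ccc1OC)C(=O)OCC | intermediate
6 | tetraethyl 2-[2-(5-hydroxy-2-methoxyphenyl)ethyl]propane-1,1,3,3-tetracarboxylate | CCOC(=O)C(C(=O)OCC)C(CCc1cc(O)ccc1OC)C(C(=O)OCC)C(=O)OCC | intermediate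
7 | 2-[2-(5-hydroxy-2-methoxyphenyl)ethyl]propane-1,1,3,3-tetracarboxylic acid | OC(=O)C(C(=O)O)C(CCc1cc(O)ccc1OC)C(C(=O)O)C(=O)O | intermediate
8 | 3-[2-(5-hydroxy-2-methoxyphenyl)ethyl]pentanedioic acid | OC(=O)CC(CCc1cc(O)ccc1OC)CC(=O)O | intermediate
9 | 3-[2-(2,6-dioxooxan-4-yl)ethyl]-4-methoxyphenyl acetate | CC(=O)Oc1ccc(OC)c(CCC2CC(=O)OC(=O)C2)c1 | intermediate
10 | (3S)-3-[2-(5-acetoxy-2-methoxyphenyl)ethyl]-5-methoxy-5-oxopentanoic acid | OC(=O)C[C@@H](CC(=O)OC)CCc1cc(OC(C)=O)ccc1OC | intermediate
11 | 1-tert-butyl 5-methyl (3R)-3-[2-(5-acetoxy-2-methoxyphenyl)ethyl]pentanedioate | CC(C)(C)OC(=O)C[C@@H](CC(=O)OC)CCc1cc(OC(C)=O)ccc1OC | intermediate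
12 | tert-butyl (3R)-3-[2-(5-hydroxy-2-methoxyphenyl)ethyl]-5-[methoxy(methyl)amino]-5-oxopentanoate | CC(C)(C)OC(=O)C[C@@H](CC(=O)N(C)OC)CCc1cc(O)ccc1OC | intermediate
13 | tert-butyl (3R)-3-[2-(5-hydroxy-2-methoxyphenyl)ethyl]-5-oxohept-6-enoate | CC(C)(C)OC(=O)C[C@@H](CC(=O)C=C)CCc1cc(O)ccc1OC | intermediate
14 | tert-butyl (3R)-3-[2-(6,6-dimethoxy-3-oxocyclohexa-1,4-dien-1-yl)ethyl]-5-oxohept-6-enoate | CC(C)(C)OC(=O)C[C@@H](CC(=O)C=C)CCC1=CC(=O)C=CC1(OC)OC | intermediate
15 | tert-butyl (3S,4Z)-5-[(tert-butyldimethylsilyl)oxy]-3-[2-(6,6-dimethoxy-3-oxocyclohexa-1,4-dien-1-yl)ethyl]hepta-4,6-dienoate | CC(C)(C)OC(=O)C[C@@H](/C=C(\O[Si](C)(C)C(C)(C)C)C=C)CCC1=CC(=O)C=CC1(OC)OC | intermediate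
16 | tricyclic cycloadduct: C3 TBS enol ether (C3=C4) of 17 | CC(C)(C)OC(=O)C[C@@H]1CC[C@]2([C@H](CC=C3O[Si](C)(C)C(C)(C)C)C(=O)C=CC2(OC)OC)[C@H]13 | intermediate
17 | tricyclic diketone: ring A′ C3 ketone, ring B C7 enone with C10 dimethyl ketal, A′/B cis, A′/cyclopentane trans, CH2CO2t-Bu on C14 | CC(C)(C)OC(=O)C[C@@H]1CC[C@]2([C@H](CCC3=O)C(=O)C=CC2(OC)OC)[C@H]13 | intermediate
18 | tricyclic ε-lactone (C26–O–C3(=O)), ring B enone/ketal as in 17 | CC(C)(C)OC(=O)C[C@@H]1CC[C@]2([C@H](CCC(=O)O3)C(=O)C=CC2(OC)OC)[C@H]13 | intermediate
19 | lithium C7 enolate from conjugate reduction of 18 | [Li+].CC(C)(C)OC(=O)C[C@@H]1CC[C@]2([C@H](CCC(=O)O3)C([O-])=CCC2(OC)OC)[C@H]13 | intermediate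
20 | C7 enol triflate of the lactone (C7(OTf)=C8) | CC(C)(C)OC(=O)C[C@@H]1CC[C@]2([C@H](CCC(=O)O3)C(OS(=O)(=O)C(F)(F)F)=CCC2(OC)OC)[C@H]13 | intermediate
21 | spiro diol (C26–OH, C3–OH), C7 enol triflate, C10 dimethyl ketal | CC(C)(C)OC(=O)C[C@@H]1CC[C@]2([C@H](CCCO)C(OS(=O)(=O)C(F)(F)F)=CCC2(OC)OC)[C@H]1O | intermediate
22 | 3,26-bis-O-TBS ether of 21 | CC(C)(C)OC(=O)C[C@@H]1CC[C@]2([C@H](CCCO[Si](C)(C)C(C)(C)C)C(OS(=O)(=O)C(F)(F)F)=CCC2(OC)OC)[C@H]1O[Si](C)(C)C(C)(C)C | intermediate
23 | C10 ketone (from 22) | CC(C)(C)OC(=O)C[C@@H]1CC[C@]2([C@H](CCCO[Si](C)(C)C(C)(C)C)C(OS(=O)(=O)C(F)(F)F)=CCC2=O)[C@H]1O[Si](C)(C)C(C)(C)C | intermediate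
24 | C10 tertiary alcohol (10S; OH cis to C26 and to the C6 chain), C7 enol triflate | CC(C)(C)OC(=O)C[C@@H]1CC[C@]2([C@H](CCCO[Si](C)(C)C(C)(C)C)C(OS(=O)(=O)C(F)(F)F)=CC[C@]2(C)O)[C@H]1O[Si](C)(C)C(C)(C)C | intermediate
25 | tributyl(1-ethoxyethenyl)stannane | CCCC[Sn](CCCC)(CCCC)C(=C)OCC | starting material
26 | C7 (1-ethoxyethenyl) diene | CC(C)(C)OC(=O)C[C@@H]1CC[C@]2([C@H](CCCO[Si](C)(C)C(C)(C)C)C(C(=C)OCC)=CC[C@]2(C)O)[C@H]1O[Si](C)(C)C(C)(C)C | intermediate
27 | C7 acetyl enone (C8=C7–C(=O)CH3) | CC(C)(C)OC(=O)C[C@@H]1CC[C@]2([C@H](CCCO[Si](C)(C)C(C)(C)C)C(C(C)=O)=CC[C@]2(C)O)[C@H]1O[Si](C)(C)C(C)(C)C | intermediate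
28 | lithium (Z)-enolate C7=C2(CH3)O–, O cis to C6 | [Li+].CC(C)(C)OC(=O)C[C@@H]1CC[C@]2([C@H](CCCO[Si](C)(C)C(C)(C)C)/C(=C(/C)[O-])CC[C@]2(C)O)[C@H]1O[Si](C)(C)C(C)(C)C | intermediate
29 | (Z)-exocyclic enol triflate C7=C2(CH3)OTf | CC(C)(C)OC(=O)C[C@@H]1CC[C@]2([C@H](CCCO[Si](C)(C)C(C)(C)C)/C(=C(/C)OS(=O)(=O)C(F)(F)F)CC[C@]2(C)O)[C@H]1O[Si](C)(C)C(C)(C)C | intermediate
30 | (Z)-N-methoxy-N-methyl amide C7=C2(CH3)C(=O)N(OMe)Me | CC(C)(C)OC(=O)C[C@@H]1CC[C@]2([C@H](CCCO[Si](C)(C)C(C)(C)C)/C(=C(/C)C(=O)N(C)OC)CC[C@]2(C)O)[C@H]1O[Si](C)(C)C(C)(C)C | intermediate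
31 | 6-methylhept-5-en-2-one | CC(=O)CCC=C(C)C | starting material
32 | 2,2-dimethoxyacetaldehyde | COC(OC)C=O | starting material
33 | 2-hydroxy-1,1-dimethoxy-8-methylnon-7-en-4-one | COC(OC)C(O)CC(=O)CCC=C(C)C | intermediate
34 | (2E)-1,1-dimethoxy-8-methylnona-2,7-dien-4-one | COC(OC)/C=C/C(=O)CCC=C(C)C | intermediate
35 | (2E)-1,1-dimethoxy-8-methyl-4-methylidenenona-2,7-diene | COC(OC)/C=C/C(=C)CCC=C(C)C | intermediate
36 | (2E)-8-methyl-4-methylidenenona-2,7-dienal | O=C/C=C/C(=C)CCC=C(C)C | intermediate
37 | dilithium salt of 30 (C10 alkoxide, ester enolate) | [Li+].[Li+].CC(C)(C)OC([O-])=C[C@@H]1CC[C@]2([C@H](CCCO[Si](C)(C)C(C)(C)C)/C(=C(/C)C(=O)N(C)OC)CC[C@]2(C)[O-])[C@H]1O[Si](C)(C)C(C)(C)C | intermediate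
38 | aldol adduct (C16 carbinol; diastereomer mixture at C15/C16) | CC(C)=CCCC(=C)/C=C/C(O)C(C(=O)OC(C)(C)C)[C@@H]1CC[C@]2([C@H](CCCO[Si](C)(C)C(C)(C)C)/C(=C(/C)C(=O)N(C)OC)CC[C@]2(C)O)[C@H]1O[Si](C)(C)C(C)(C)C | intermediate
39 | C16 methanesulfonate of 38 | CC(C)=CCCC(=C)/C=C/C(OS(C)(=O)=O)C(C(=O)OC(C)(C)C)[C@@H]1CC[C@]2([C@H](CCCO[Si](C)(C)C(C)(C)C)/C(=C(/C)C(=O)N(C)OC)CC[C@]2(C)O)[C@H]1O[Si](C)(C)C(C)(C)C | intermediate
40 | tert-butyl (15E,17E)-trienoate with (2Z)-N-methoxy-N-methyl amide, 3,26-bis-O-TBS | C=C(/C=C/C=C(/C(=O)OC(C)(C)C)[C@@H]1CC[C@]2([C@H](CCCO[Si](C)(C)C(C)(C)C)/C(=C(/C)C(=O)N(C)OC)CC[C@]2(C)O)[C@H]1O[Si](C)(C)C(C)(C)C)CCC=C(C)C | intermediate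
41 | 3,26-bis-O-TBS ether of the target | C=C(/C=C/C=C(/CO)[C@@H]1CC[C@]2([C@H](CCCO[Si](C)(C)C(C)(C)C)/C(=C(/C)C=O)CC[C@]2(C)O)[C@H]1O[Si](C)(C)C(C)(C)C)CCC=C(C)C | intermediate
42 | CNP0246965.1, (2Z,6R,10S,11S,14S,15E,17E,26S) | C=C(/C=C/C=C(/CO)[C@@H]1CC[C@]2([C@H](CCCO)/C(=C(/C)C=O)CC[C@]2(C)O)[C@H]1O)CCC=C(C)C | target

## Step count and least certain steps

Total: 24 steps. Longest linear sequence: 21 steps (steps 1–18 and 22–24); steps 19–21 make the trienal 36.

**Step 9 (key step).** The cycloaddition may go partly through the exo mode (tether under the diene), which gives the cis-hydrindane with C11 and C6 inverted relative to C14. Other risks are weak discrimination of the diene faces by the C14 arm, polymerisation of the vinyl ketone or dienol ether before ring closure, and epimerisation at C26 or C6 when the C3 ketone is released. Fallback: set out from 14 and run the same bond construction stepwise and ionically. A mild base (Cs2CO3, MeCN, 0 °C) should add the C26 enolate to C11 (5-exo Michael) to give the spiro Michael adduct F1, in which C26 is α to the acryloyl ketone and can equilibrate to the isomer trans to the C14 arm. F1 is then closed by the second Michael addition of the ring-B enolate (C6) to the vinyl ketone terminus C5 (6-endo; LiHMDS or TMSI/(Me3Si)2NH), which returns to the route at 17.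

**Step 17.** The enolate geometry may leak, either by reduction through the s-cis conformer or by equilibration of the enolate before triflation, which would give the 2E series. Partial reduction of the tert-butyl ester is also possible. Fallback: set out from 24 and hydrolyse the C7 enol triflate (CsOH, THF–H2O) to the saturated C7 ketone F3. Horner–Wadsworth–Emmons olefination of F3 with diethyl {1-[methoxy(methyl)carbamoyl]ethyl}phosphonate (NaH, DME, 80 °C) gives 30 together with its 2E isomer F4. Chromatographic separation returns to the route at 30; this is not stereoselective, but the geometry is then fixed by isolation.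

**Step 15.** The facial bias at C10 may be insufficient or reversed in the half-chair imposed by the C7=C8 enol triflate, and the β,γ-unsaturated ketone may be enolised or drawn into conjugation. Fallback: set out from 23, make the 1,1-disubstituted alkene F2 by Wittig methylenation, and hydrate it under Mukaiyama conditions (Mn(dpm)3, PhSiH3, O2, i-PrOH) to return at 24. In this sequence the oxygen, not the methyl carbon, enters from the more accessible face, so it gives the C10 epimer complementary to the organometallic addition if that one goes the wrong way.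

**Step 22.** LDA may deprotonate the γ-positions (C8, C6) of the unsaturated amide, which would erode the C2=C7 geometry or C6. The trienal may self-condense or dimerise, and the elimination may give some 15Z enoate. Fallback: set out from 29, which has no carbonyl on the tetrasubstituted alkene, and carry out the same aldol condensation with 36 there to give the trienoate enol triflate F5. Aminocarbonylation of F5 under the conditions of step 18 returns to the route at 40.

## Further compounds

F1 | step 9 | spiro Michael adduct (C26–C11 bond closed; C26 bears the acryloyl group; ring B C7 enone with C6H2 and C10 dimethyl ketal) | CC(C)(C)OC(=O)C[C@@H]1CC[C@]2(CC(=O)C=CC2(OC)OC)[C@H]1C(=O)C=C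
F2 | step 15 | C10 methylidene analogue of 23 | CC(C)(C)OC(=O)C[C@@H]1CC[C@]2([C@H](CCCO[Si](C)(C)C(C)(C)C)C(OS(=O)(=O)C(F)(F)F)=CCC2=C)[C@H]1O[Si](C)(C)C(C)(C)C
F3 | step 17 | saturated C7 ketone from hydrolysis of 24 | CC(C)(C)OC(=O)C[C@@H]1CC[C@]2([C@H](CCCO[Si](C)(C)C(C)(C)C)C(=O)CC[C@]2(C)O)[C@H]1O[Si](C)(C)C(C)(C)C
F4 | step 17 | (2E) isomer of 30 | CC(C)(C)OC(=O)C[C@@H]1CC[C@]2([C@H](CCCO[Si](C)(C)C(C)(C)C)/C(=C(\C)C(=O)N(C)OC)CC[C@]2(C)O)[C@H]1O[Si](C)(C)C(C)(C)C
F5 | step 22 | tert-butyl (15E,17E)-trienoate carrying the (Z)-exocyclic enol triflate | C=C(/C=C/C=C(/C(=O)OC(C)(C)C)[C@@H]1CC[C@]2([C@H](CCCO[Si](C)(C)C(C)(C)C)/C(=C(/C)OS(=O)(=O)C(F)(F)F)CC[C@]2(C)O)[C@H]1O[Si](C)(C)C(C)(C)C)CCC=C(C)C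
A1 | alternative 1 | monocyclic C26 aldehyde (ene substrate): ring B as in 42 with C1 as dimethyl acetal, C3–O and C27–O as TBS ethers, open C12–C24 chain with C14=C15 and C17=C18 | CC(C)=CCCC(=C)/C=C/C/C(CO[Si](C)(C)C(C)(C)C)=C/CC[C@]2([C@H](CCCO[Si](C)(C)C(C)(C)C)/C(=C(/C)C(OC)OC)CC[C@]2(C)O)C=O
A2 | alternative 2 | 1-[trans-6-allyl-5-isopropenyl-2-methylcyclohex-1-en-1-yl]cyclobutan-1-ol | OC1(CCC1)C2=C(C)CC[C@H](C(C)=C)[C@H]2CC=C
A3 | alternative 2 | C10/C11 epoxide of A2 on the face of the C6 allyl group | OC1(CCC1)[C@]23O[C@@]2(C)CC[C@H](C(C)=C)[C@H]3CC=C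
A4 | alternative 2 | spiro ketol: 7-allyl-10-hydroxy-8-isopropenyl-10-methylspiro[4.5]decan-1-one (spiro numbering) | C1CC[C@]2([C@H](CC=C)[C@@H](C(C)=C)CC[C@]2(C)O)C1=O
A5 | alternative 3 | spiro-fused cyclopentene oxide (C14/C26 epoxide syn to C10; ring B as in A1) | [C@H]13CC[C@]2([C@H](CCCO[Si](C)(C)C(C)(C)C)/C(=C(/C)C(OC)OC)CC[C@]2(C)O)[C@H]1O3
A6 | alternative 3 | side-chain vinyl iodide, (2Z,4E)-2-iodo-10-methyl-6-methylideneundeca-2,4,9-trien-1-ol TBS ether | CC(C)=CCCC(=C)/C=C/C=C(/CO[Si](C)(C)C(C)(C)C)I
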